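**Plan**

- Retrosynthesis: the C8 ester is cut to (2S,3S)-epoxyangelic acid and the O6–C12 lactone is traced back to a 6,12-diol kept as its bis-silyl ether; then the ring bond C2–C3 is cut, then C9–C10, then C6–C7.
- Forward: a C3–C6 sulfonyl enal and a glyceraldehyde-derived bromomethyl enoate give the 6,7-cis lactone (C6–C7); this is reduced and silylated; a Z-alkenylmagnesium reagent adds at C9 (C9–C10); the C2 alcohol becomes the bromide.
- The ten-membered carbocycle closes first, at C2–C3; the sulfone is then removed, C8 is esterified, and the α-methylene lactone ring is re-formed last by oxidation of the 6,12-diol.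
- Enabling feature: C2–C3 is the only CH2–CH2 bond of the ten-membered ring and both carbons are allylic (to Z-C1=C10 and to E-C4=C5), so a C3 sulfonyl allyl anion and a C2 allylic bromide can be joined without making or moving an alkene.
- Stereochemistry: C8 comes from (R)-solketal; C7 and C6 from the chair Barbier transition state (Felkin sense at C8, syn adduct, hence cis lactone); C9 from chelate-controlled addition next to the C8 OPMB group; the epoxide from a Sharpless epoxidation with D-(−)-tartrate. E-C4=C5 comes from the starting chloride and Z-C1=C10 from hydroalumination–iodination of 2-butyn-1-ol.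

Key step: step 20

**Remarks on the chemistry**

- Locants follow the germacranolide skeleton of the target: ring carbons C1–C10, C11(=C13H2)–C12 on C7, C14 the methyl on C10, C15 the methyl on C4.
- The C3 sulfonyl centre formed in step 20 is expected as an epimer mixture. One epimer (3S) is drawn; both converge in step 21.
- Compounds 8, 16 and 42 are epimer mixtures at a centre that is removed or oxidised later.
- CIP descriptors at C7 change with the O6 substituent (7S with OH or acyl, 7R with OSi); the spatial arrangement is the same throughout.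

**Route**

Step 1
Reactants: 1 (E)-4-chloro-3-methylbut-2-en-1-yl acetate
Product: 2 (E)-3-methyl-4-(phenylsulfonyl)but-2-en-1-yl acetate
Conditions: PhSO2Na, DMF, rt
Reagents that add atoms: sodium benzenesulfinate, [Na+].[O-]S(=O)c1ccccc1
Why: SN2 displacement of the primary allylic chloride by sulfur of the sulfinate (sulfone synthesis by sulfinate S-alkylation), which leaves the E alkene and the acetate untouched.

Step 2
Reactants: 2 (E)-3-methyl-4-(phenylsulfonyl)but-2-en-1-yl acetate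
Product: 3 (E)-3-methyl-4-(phenylsulfonyl)but-2-en-1-ol
Conditions: K2CO3 (cat.), MeOH, 0 °C
Reagents that add atoms: none
Why: Base-catalysed transesterification (Zemplén-type methanolysis) frees the allylic alcohol, and at 0 °C the allyl sulfone should not isomerise to the vinyl sulfone.

Step 3
Reactants: 3 (E)-3-methyl-4-(phenylsulfonyl)but-2-en-1-ol
Product: 4 (E)-3-methyl-4-(phenylsulfonyl)but-2-enal
Conditions: MnO2, CH2Cl2, rt
Reagents that add atoms: none
Why: MnO2 oxidation of a primary allylic alcohol under neutral conditions should keep the E geometry and the acidic CH2SO2Ph position intact.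

Step 4
Reactants: 5 (R)-solketal
Product: 6 (4S)-2,2-dimethyl-1,3-dioxolane-4-carbaldehyde
Conditions: (COCl)2, DMSO, CH2Cl2, −78 °C; Et3N, −78 → 0 °C; used crude
Reagents that add atoms: none
Why: Swern oxidation gives the α-alkoxy aldehyde without epimerisation at low temperature.

Step 5
Reactants: 6 (4S)-2,2-dimethyl-1,3-dioxolane-4-carbaldehyde; 7 methyl acrylate
Product: 8 methyl 2-{[(4S)-2,2-dimethyl-1,3-dioxolan-4-yl](hydroxy)methyl}prop-2-enoate (carbinol epimers)
Conditions: DABCO, 1,4-dioxane/H2O 1:1, rt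
Reagents that add atoms: none
Why: Morita–Baylis–Hillman reaction of the acrylate with the aldehyde; the new carbinol centre forms as a mixture and is erased in step 6.

Step 6
Reactants: 8 methyl 2-{[(4S)-2,2-dimethyl-1,3-dioxolan-4-yl](hydroxy)methyl}prop-2-enoate
Product: 9 methyl (2Z)-2-(bromomethyl)-3-[(4R)-2,2-dimethyl-1,3-dioxolan-4-yl]prop-2-enoate
Conditions: NBS, Me2S, CH2Cl2, 0 °C → rt
Reagents that add atoms: N-bromosuccinimide, O=C1CCC(=O)N1Br
Why: Corey–Kim-type activation of the allylic alcohol and SN2′ return of bromide should give the conjugated trisubstituted enoate with the dioxolane cis to CH2Br (2Z), under neutral conditions that spare the acetonide.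

Step 7
Reactants: 4 (E)-3-methyl-4-(phenylsulfonyl)but-2-enal; 9 methyl (2Z)-2-(bromomethyl)-3-[(4R)-2,2-dimethyl-1,3-dioxolan-4-yl]prop-2-enoate
Product: 12 (4S,5S)-4-[(4R)-2,2-dimethyl-1,3-dioxolan-4-yl]-3-methylidene-5-[(1E)-2-methyl-3-(phenylsulfonyl)prop-1-en-1-yl]oxolan-2-one (6S,7S,8R cis-lactone), via allylzinc bromide 10 (not isolated), via hydroxy ester 11 (not isolated)
Conditions: Zn dust, THF/sat. aq. NH4Cl, 0 °C → rt; then PPTS (cat.), toluene, 60 °C
Reagents that add atoms: none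
Why: Barbier allylation followed by lactonisation: the Z-allylzinc 10 adds through its γ-carbon in a chair (Zimmerman–Traxler) transition state with the dioxolanyl group axial, which gives the 6,7-syn adduct 11 and hence the cis lactone, while the C8 centre, held with its C–H eclipsing the allyl double bond by allylic 1,3-strain, should direct the enal to the face anti to the C8–O bond (Felkin–Anh sense), setting 7S and 6S.

Step 8
Reactants: 12 cis-lactone (6S,7S,8R)
Product: 13 diol (6S,7S,8R): 3-SO2Ph, 4E, 6-OH, 12-OH, 8,9-O-isopropylidene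
Conditions: i-Bu2AlH, CH2Cl2, −78 → 0 °C; Rochelle salt work-up
Reagents that add atoms: none
Why: i-Bu2AlH reduces the α-methylene lactone by two 1,2-hydride additions to the 2-methylene-1,4-diol, while sulfone, acetonide and alkenes are inert at low temperature.

Step 9
Reactants: 13 diol (6S,7S,8R)
Product: 14 bis-TBS ether (6S,7R,8R): 6-OTBS, 12-OTBS, 8,9-O-isopropylidene
Conditions: TBSOTf, 2,6-lutidine, CH2Cl2, −78 → 0 °C
Reagents that add atoms: tert-butyldimethylsilyl triflate, CC(C)(C)[Si](C)(C)OS(=O)(=O)C(F)(F)F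
Why: Silyl triflate silylation protects the primary and the hindered secondary allylic alcohol alike, so the lactone is stored without any carbonyl or free OH at C6/C12.

Step 10
Reactants: 14 bis-TBS ether (6S,7R,8R)
Product: 15 8,9-diol (6S,7R,8R): 6-OTBS, 12-OTBS, 8-OH, 9-OH
Conditions: CeCl3·7H2O, oxalic acid (cat.), MeCN, rt
Reagents that add atoms: none
Why: Mild Lewis-acid-assisted hydrolysis of a terminal acetonide, a method that should leave TBS ethers in place.

Step 11
Reactants: 15 8,9-diol (6S,7R,8R)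
Product: 16 8,9-O-(4-methoxybenzylidene) acetal (6S,7R,8R; acetal epimers)
Conditions: 4-MeOC6H4CH(OMe)2, PPTS (cat.), CH2Cl2, rt
Reagents that add atoms: 4-methoxybenzaldehyde dimethyl acetal, COC(OC)c1ccc(OC)cc1
Why: Acid-catalysed transacetalisation gives the five-membered p-methoxybenzylidene acetal, and both acetal epimers serve in step 12.

Step 12
Reactants: 16 8,9-O-(4-methoxybenzylidene) acetal
Product: 17 primary alcohol (6S,7R,8R): 8-OPMB, 9-OH, 6-OTBS, 12-OTBS
Conditions: i-Bu2AlH, CH2Cl2, −78 → 0 °C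
Reagents that add atoms: none
Why: Reductive acetal opening: aluminium binds the less hindered primary oxygen, so hydride delivery should leave the PMB group on O8 and free the C9 alcohol.

Step 13
Reactants: 17 primary alcohol (6S,7R,8R)
Product: 18 C9 aldehyde (6S,7R,8R): 8-OPMB, 6-OTBS, 12-OTBS
Conditions: Dess–Martin periodinane, NaHCO3, CH2Cl2, 0 °C → rt; used at once
Reagents that add atoms: none
Why: Buffered Dess–Martin oxidation should give the α-alkoxy aldehyde without epimerising C8.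

Step 14
Reactants: 19 2-butyn-1-ol
Product: 21 (2Z)-3-iodobut-2-en-1-ol, via vinylalanate 20 (not isolated)
Conditions: NaAlH2(OCH2CH2OMe)2, THF, 0 °C → rt; then I2, −78 → 0 °C
Reagents that add atoms: iodine, II
Why: Hydroxyl-directed trans-hydroalumination places aluminium on C3 in a five-membered alanate, and iodinolysis with retention gives the Z iodo allylic alcohol.

Step 15
Reactants: 21 (2Z)-3-iodobut-2-en-1-ol
Product: 22 (2Z)-3-iodobut-2-en-1-yl triethylsilyl ether
Conditions: TESCl, imidazole, CH2Cl2, 0 °C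
Reagents that add atoms: chlorotriethylsilane, CC[Si](Cl)(CC)CC
Why: Standard silylation; the TES ether is chosen because it can later be removed in the presence of TBS and TIPS ethers.

Step 16
Reactants: 18 C9 aldehyde (6S,7R,8R); 22 (2Z)-3-iodobut-2-en-1-yl triethylsilyl ether
Product: 25 C9 alcohol (1(10)Z,4E,6S,7R,8R,9R): 2-OTES, 9-OH, 8-OPMB, 6-OTBS, 12-OTBS, 3-SO2Ph, via alkenyllithium 23 (not isolated), via alkenylmagnesium bromide 24 (not isolated)
Conditions: 22, t-BuLi, Et2O, −78 °C; MgBr2·OEt2, −78 → −40 °C; then 18, CH2Cl2, −78 °C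
Reagents that add atoms: none
Why: Iodine–lithium exchange with retention, transmetalation to magnesium and Cram-chelate addition: magnesium bridges the aldehyde oxygen and the C8 OPMB oxygen and the alkenyl group attacks anti to C7, which should give the 8,9-syn (9R) alcohol with Z-C1=C10 in place, and at −78 °C addition to the aldehyde should outrun deprotonation next to the sulfone.

Step 17
Reactants: 25 C9 alcohol (9R)
Product: 26 C9 TIPS ether: 2-OTES, 9-OTIPS, 8-OPMB, 6-OTBS, 12-OTBS, 3-SO2Ph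
Conditions: TIPSOTf, 2,6-lutidine, CH2Cl2, 0 °C → rt
Reagents that add atoms: triisopropylsilyl triflate, CC(C)[Si](OS(=O)(=O)C(F)(F)F)(C(C)C)C(C)C
Why: Silyl triflate silylation of the hindered secondary allylic alcohol, needed because a free C9 alkoxide would close a dihydrofuran on the C2 bromide.

Step 18
Reactants: 26 C9 TIPS ether
Product: 27 C2 alcohol: 2-OH, 9-OTIPS, 8-OPMB, 6-OTBS, 12-OTBS, 3-SO2Ph
Conditions: PPTS (cat.), MeOH/CH2Cl2 1:1, 0 °C
Reagents that add atoms: none
Why: Acid-catalysed methanolysis should cleave the primary TES ether much faster than TBS or TIPS ethers.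

Step 19
Reactants: 27 C2 alcohol
Product: 28 C2 bromide, (1(10)Z,4E,6S,7R,8R,9R)-2-bromo-3-(phenylsulfonyl)-6,12-bis(TBS-oxy)-8-(PMB-oxy)-9-(TIPS-oxy)-2,3-secogermacra-1(10),4,11(13)-triene
Conditions: CBr4, PPh3, CH2Cl2, −20 → 0 °C; used at once
Reagents that add atoms: carbon tetrabromide, BrC(Br)(Br)Br
Why: Appel bromination converts the primary allylic alcohol into the bromide by SN2 at low temperature, without allylic transposition or Z/E change.

Step 20
Reactants: 28 C2 bromide / C3 sulfone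
Product: 30 (1(10)Z,4E,6S,7R,8R,9R)-3-(phenylsulfonyl)-6,12-bis(TBS-oxy)-8-(PMB-oxy)-9-(TIPS-oxy)germacra-1(10),4,11(13)-triene (C3 epimers; 3S drawn), via lithiated sulfone 29 (not isolated)
Conditions: LiN(SiMe3)2 (1.5 equiv), THF, slow addition of 28 to a final concentration of about 0.003 M, −78 → 0 °C
Reagents that add atoms: none
Why: LiN(SiMe3)2 removes the C3 proton next to the sulfone, the only acidic C–H in 28, and the allyl anion 29 displaces the primary allylic bromide at C2 through its sulfonyl-bearing α-carbon in an SN2 reaction, forming C2–C3. The closest known reaction type is the macrocyclising alkylation of allylic sulfone carbanions by allylic halides used for germacrane and cembrane rings. The ten-membered carbocycle closes in the 10-exo-tet mode under high dilution, and the Z-C1=C10 and E-C4=C5 alkenes on either side of the new bond, together with the four contiguous substituted carbons C6–C9, limit the chain to folded conformers. The new C3 centre is not controlled and need not be, because C3 becomes CH2 in step 21. The step needs α- over γ-alkylation of the anion and SN2 over SN2′ at the bromide: sulfonyl allyl anions react at the α-carbon, and the γ or SN2′ paths would give eight-membered rings or a quaternary C10, so both alkene geometries should be kept. With no carbonyl in 28, lithium as counter-ion and low temperature, vinylogous loss of the C6 silanolate from 29 should be slower than ring closure.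

Step 21
Reactants: 30 macrocyclic C3 sulfone
Product: 31 (1(10)Z,4E,6S,7R,8R,9R)-6,12-bis(TBS-oxy)-8-(PMB-oxy)-9-(TIPS-oxy)germacra-1(10),4,11(13)-triene
Conditions: PdCl2(dppp) (10 mol %), LiBHEt3, THF, 0 °C → rt
Reagents that add atoms: none
Why: Palladium-catalysed reductive desulfonylation: zerovalent palladium, formed from the divalent precatalyst and hydride, ionises the allylic sulfone to a π-allyl complex and hydride should be delivered to C3, the terminus remote from the C6 oxygen, so that E-C4=C5 is kept.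

Step 22
Reactants: 31 desulfonylated macrocycle
Product: 32 C8 alcohol (6S,7R,8R,9R): 8-OH, 9-OTIPS, 6-OTBS, 12-OTBS
Conditions: DDQ, CH2Cl2/pH 7 buffer 10:1, 0 °C
Reagents that add atoms: none
Why: Oxidative cleavage of the PMB ether by DDQ through the benzylic oxocarbenium ion; silyl ethers and unconjugated alkenes should be stable under buffered conditions.

Step 23
Reactants: 33 angelic acid
Product: 34 (2Z)-2-methylbut-2-en-1-ol
Conditions: LiAlH4, Et2O, 0 °C → rt
Reagents that add atoms: none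
Why: LiAlH4 reduces the carboxylic acid to the allylic alcohol by 1,2-reduction with the Z alkene retained.

Step 24
Reactants: 34 (2Z)-2-methylbut-2-en-1-ol
Product: 35 [(2R,3S)-2,3-dimethyloxiran-2-yl]methanol
Conditions: Ti(OiPr)4, D-(−)-diisopropyl tartrate, t-BuOOH, 4 Å MS, CH2Cl2, −20 °C
Reagents that add atoms: tert-butyl hydroperoxide, CC(C)(C)OO
Why: Sharpless asymmetric epoxidation; with the D-(−)-tartrate the oxygen should be delivered to the face that gives the (2R,3S) epoxy alcohol, the two methyl groups staying trans.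

Step 25
Reactants: 35 [(2R,3S)-2,3-dimethyloxiran-2-yl]methanol
Product: 37 (2S,3S)-2,3-dimethyloxirane-2-carboxylic acid, via epoxy aldehyde 36 (not isolated)
Conditions: RuCl3 (cat.), NaIO4, MeCN/CCl4/H2O, rt
Reagents that add atoms: water, O
Why: Ruthenium tetroxide oxidation (RuCl3/NaIO4) of an epoxy alcohol to the glycidic acid through the aldehyde hydrate; the epoxide carbons are untouched and the 2R to 2S change is only a change of priorities.

Step 26
Reactants: 32 C8 alcohol; 37 (2S,3S)-2,3-dimethyloxirane-2-carboxylic acid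
Product: 39 C8 ester (6S,7R,8R,9R): 8-O-[(2S,3S)-2,3-dimethyloxirane-2-carbonyl], 9-OTIPS, 6-OTBS, 12-OTBS, via mixed anhydride 38 (not isolated)
Conditions: 37, 2,4,6-trichlorobenzoyl chloride, Et3N, toluene, rt; then 32, DMAP, rt → 40 °C
Reagents that add atoms: none
Why: Yamaguchi esterification: DMAP attacks the mixed anhydride at the less hindered glycidyl carbonyl and passes the acyl group to the hindered C8 alcohol, and since the acid has no α-hydrogen it cannot epimerise or isomerise.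

Step 27
Reactants: 39 C8 ester
Product: 40 6,12-diol (6S,7S,8R,9R): 6-OH, 12-OH, 8-ester, 9-OTIPS
Conditions: HF·pyridine, pyridine, THF, 0 °C → rt
Reagents that add atoms: none
Why: Buffered fluoride desilylation should remove the two TBS ethers faster than the bulkier TIPS ether, with the glycidic ester untouched.

Step 28
Reactants: 40 6,12-diol
Product: 43 9-O-TIPS lactone (6S,7S,8R,9R), via hydroxy enal 41 (not isolated), via lactol 42 (not isolated)
Conditions: TEMPO (cat.), PhI(OAc)2, CH2Cl2, rt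
Reagents that add atoms: none
Why: Oxoammonium oxidation (TEMPO/PhI(OAc)2) is selective for the primary allylic alcohol; the enal is trapped by the C6 hydroxyl as a lactol that is oxidised further (oxidative lactonisation), which should give the 6,7-cis α-methylene lactone.

Step 29
Reactants: 43 9-O-TIPS lactone
Product: 44 CNP0318223.3, (1(10)Z,4E,6S,7S,8R,9R)-9-hydroxy-8-[(2S,3S)-2,3-dimethyloxirane-2-carbonyloxy]germacra-1(10),4,11(13)-trien-12,6-olide
Conditions: HF·pyridine (excess), THF, 0 °C → rt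
Reagents that add atoms: none
Why: Acidic fluoride cleaves the TIPS ether, and the non-basic medium should avoid C8 to C9 acyl migration and conjugate addition to the α-methylene lactone.

**Compound list**

1 | (E)-4-chloro-3-methylbut-2-en-1-yl acetate | CC(=O)OC/C=C(\C)CCl | starting material
2 | (E)-3-methyl-4-(phenylsulfonyl)but-2-en-1-yl acetate | CC(=O)OC/C=C(\C)CS(=O)(=O)c1ccccc1 | intermediate
3 | (E)-3-methyl-4-(phenylsulfonyl)but-2-en-1-ol | OC/C=C(\C)CS(=O)(=O)c1ccccc1 | intermediate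
4 | (E)-3-methyl-4-(phenylsulfonyl)but-2-enal (C3–C6 with C15) | O=C/C=C(\C)CS(=O)(=O)c1ccccc1 | intermediate
5 | (R)-solketal, [(4R)-2,2-dimethyl-1,3-dioxolan-4-yl]methanol | OC[C@@H]1COC(C)(C)O1 | starting material
6 | (4S)-2,2-dimethyl-1,3-dioxolane-4-carbaldehyde | O=C[C@@H]1COC(C)(C)O1 | intermediate
7 | methyl acrylate | C=CC(=O)OC | starting material
8 | methyl 2-{[(4S)-2,2-dimethyl-1,3-dioxolan-4-yl](hydroxy)methyl}prop-2-enoate (carbinol epimers) | COC(=O)C(=C)C(O)[C@@H]1COC(C)(C)O1 | intermediate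
9 | methyl (2Z)-2-(bromomethyl)-3-[(4R)-2,2-dimethyl-1,3-dioxolan-4-yl]prop-2-enoate | COC(=O)/C(CBr)=C/[C@@H]1COC(C)(C)O1 | intermediate
10 | allylzinc bromide from 9 (zinc on the former CH2Br carbon, dioxolane (4R)) | COC(=O)/C(C[Zn]Br)=C/[C@@H]1COC(C)(C)O1 | intermediate (not isolated)
11 | methyl (3S,4S,5E)-3-[(4R)-2,2-dimethyl-1,3-dioxolan-4-yl]-4-hydroxy-6-methyl-2-methylidene-7-(phenylsulfonyl)hept-5-enoate | COC(=O)C(=C)[C@H]([C@@H]1COC(C)(C)O1)[C@@H](O)/C=C(\C)CS(=O)(=O)c1ccccc1 | intermediate (not isolated)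
12 | (4S,5S)-4-[(4R)-2,2-dimethyl-1,3-dioxolan-4-yl]-3-methylidene-5-[(1E)-2-methyl-3-(phenylsulfonyl)prop-1-en-1-yl]oxolan-2-one | C=C1C(=O)O[C@@H](/C=C(\C)CS(=O)(=O)c2ccccc2)[C@H]1[C@@H]3COC(C)(C)O3 | intermediate
13 | diol (6S,7S,8R): 3-SO2Ph, 4E, 6-OH, 12-OH, 8,9-O-isopropylidene | C=C(CO)[C@H]([C@@H]1COC(C)(C)O1)[C@@H](O)/C=C(\C)CS(=O)(=O)c1ccccc1 | intermediate
14 | bis-TBS ether (6S,7R,8R): 6-OTBS, 12-OTBS, 8,9-O-isopropylidene | C=C(CO[Si](C)(C)C(C)(C)C)[C@H]([C@@H]1COC(C)(C)O1)[C@@H](O[Si](C)(C)C(C)(C)C)/C=C(\C)CS(=O)(=O)c1ccccc1 | intermediate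
15 | 8,9-diol (6S,7R,8R): 6-OTBS, 12-OTBS | C=C(CO[Si](C)(C)C(C)(C)C)[C@H]([C@@H](O)CO)[C@@H](O[Si](C)(C)C(C)(C)C)/C=C(\C)CS(=O)(=O)c1ccccc1 | intermediate
16 | 8,9-O-(4-methoxybenzylidene) acetal (6S,7R,8R; acetal epimers) | C=C(CO[Si](C)(C)C(C)(C)C)[C@H]([C@@H]1COC(c2ccc(OC)cc2)O1)[C@@H](O[Si](C)(C)C(C)(C)C)/C=C(\C)CS(=O)(=O)c1ccccc1 | intermediate
17 | primary alcohol (6S,7R,8R): 8-OPMB, 9-OH, 6-OTBS, 12-OTBS | C=C(CO[Si](C)(C)C(C)(C)C)[C@H]([C@@H](OCc1ccc(OC)cc1)CO)[C@@H](O[Si](C)(C)C(C)(C)C)/C=C(\C)CS(=O)(=O)c1ccccc1 | intermediate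
18 | C9 aldehyde (6S,7R,8R): 8-OPMB, 6-OTBS, 12-OTBS | C=C(CO[Si](C)(C)C(C)(C)C)[C@H]([C@@H](OCc1ccc(OC)cc1)C=O)[C@@H](O[Si](C)(C)C(C)(C)C)/C=C(\C)CS(=O)(=O)c1ccccc1 | intermediate
19 | 2-butyn-1-ol | CC#CCO | starting material
20 | sodium cyclic vinylalanate from 19 (2-methyl-5H-1,2-oxaluminole-type aluminate, aluminium on C3) | CC1=CCO[Al-]1(OCCOC)OCCOC.[Na+] | intermediate (not isolated)
21 | (2Z)-3-iodobut-2-en-1-ol | C/C(I)=C/CO | intermediate
22 | (2Z)-3-iodobut-2-en-1-yl triethylsilyl ether | C/C(I)=C/CO[Si](CC)(CC)CC | intermediate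
23 | alkenyllithium from 22 (lithium cis to CH2OTES) | C/C([Li])=C/CO[Si](CC)(CC)CC | intermediate (not isolated)
24 | alkenylmagnesium bromide from 23 (magnesium cis to CH2OTES) | C/C([Mg]Br)=C/CO[Si](CC)(CC)CC | intermediate (not isolated)
25 | C9 alcohol (1(10)Z,4E,6S,7R,8R,9R): 2-OTES, 9-OH, 8-OPMB, 6-OTBS, 12-OTBS, 3-SO2Ph | CC[Si](CC)(CC)OC/C=C(/C)[C@@H](O)[C@H](OCc1ccc(OC)cc1)[C@@H](C(=C)CO[Si](C)(C)C(C)(C)C)[C@@H](O[Si](C)(C)C(C)(C)C)/C=C(\C)CS(=O)(=O)c1ccccc1 | intermediate
26 | C9 TIPS ether of 25 | CC[Si](CC)(CC)OC/C=C(/C)[C@@H](O[Si](C(C)C)(C(C)C)C(C)C)[C@H](OCc1ccc(OC)cc1)[C@@H](C(=C)CO[Si](C)(C)C(C)(C)C)[C@@H](O[Si](C)(C)C(C)(C)C)/C=C(\C)CS(=O)(=O)c1ccccc1 | intermediate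
27 | C2 alcohol: 2-OH, 9-OTIPS, 8-OPMB, 6-OTBS, 12-OTBS, 3-SO2Ph | OC/C=C(/C)[C@@H](O[Si](C(C)C)(C(C)C)C(C)C)[C@H](OCc1ccc(OC)cc1)[C@@H](C(=C)CO[Si](C)(C)C(C)(C)C)[C@@H](O[Si](C)(C)C(C)(C)C)/C=C(\C)CS(=O)(=O)c1ccccc1 | intermediate
28 | C2 bromide / C3 sulfone, (1(10)Z,4E,6S,7R,8R,9R)-2-bromo-3-(phenylsulfonyl)-6,12-bis(TBS-oxy)-8-(PMB-oxy)-9-(TIPS-oxy)-2,3-secogermacra-1(10),4,11(13)-triene | BrC/C=C(/C)[C@@H](O[Si](C(C)C)(C(C)C)C(C)C)[C@H](OCc1ccc(OC)cc1)[C@@H](C(=C)CO[Si](C)(C)C(C)(C)C)[C@@H](O[Si](C)(C)C(C)(C)C)/C=C(\C)CS(=O)(=O)c1ccccc1 | intermediate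
29 | C3-lithiated sulfone from 28 | BrC/C=C(/C)[C@@H](O[Si](C(C)C)(C(C)C)C(C)C)[C@H](OCc1ccc(OC)cc1)[C@@H](C(=C)CO[Si](C)(C)C(C)(C)C)[C@@H](O[Si](C)(C)C(C)(C)C)/C=C(\C)C([Li])S(=O)(=O)c1ccccc1 | intermediate (not isolated)
30 | (1(10)Z,4E,6S,7R,8R,9R)-3-(phenylsulfonyl)-6,12-bis(TBS-oxy)-8-(PMB-oxy)-9-(TIPS-oxy)germacra-1(10),4,11(13)-triene (3S epimer drawn) | CC(C)(C)[Si](C)(C)O[C@H]1/C=C(\C)[C@@H](S(=O)(=O)c2ccccc2)C/C=C(/C)[C@@H](O[Si](C(C)C)(C(C)C)C(C)C)[C@H](OCc2ccc(OC)cc2)[C@H]1C(=C)CO[Si](C)(C)C(C)(C)C | intermediate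
31 | (1(10)Z,4E,6S,7R,8R,9R)-6,12-bis(TBS-oxy)-8-(PMB-oxy)-9-(TIPS-oxy)germacra-1(10),4,11(13)-triene | CC(C)(C)[Si](C)(C)O[C@H]1/C=C(\C)CC/C=C(/C)[C@@H](O[Si](C(C)C)(C(C)C)C(C)C)[C@H](OCc2ccc(OC)cc2)[C@H]1C(=C)CO[Si](C)(C)C(C)(C)C | intermediate
32 | C8 alcohol (6S,7R,8R,9R): 8-OH, 9-OTIPS, 6-OTBS, 12-OTBS | CC(C)(C)[Si](C)(C)O[C@H]1/C=C(\C)CC/C=C(/C)[C@@H](O[Si](C(C)C)(C(C)C)C(C)C)[C@H](O)[C@H]1C(=C)CO[Si](C)(C)C(C)(C)C | intermediate
33 | angelic acid, (2Z)-2-methylbut-2-enoic acid | C/C=C(/C)C(=O)O | starting material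
34 | (2Z)-2-methylbut-2-en-1-ol | C/C=C(/C)CO | intermediate
35 | [(2R,3S)-2,3-dimethyloxiran-2-yl]methanol | OC[C@@]1(C)O[C@H]1C | intermediate
36 | (2S,3S)-2,3-dimethyloxirane-2-carbaldehyde | O=C[C@@]1(C)O[C@H]1C | intermediate (not isolated)
37 | (2S,3S)-2,3-dimethyloxirane-2-carboxylic acid | OC(=O)[C@@]1(C)O[C@H]1C | intermediate
38 | (2S,3S)-2,3-dimethyloxirane-2-carboxylic 2,4,6-trichlorobenzoic anhydride | O=C(OC(=O)[C@@]1(C)O[C@H]1C)c1c(Cl)cc(Cl)cc1Cl | intermediate (not isolated)
39 | C8 ester (6S,7R,8R,9R): 8-O-[(2S,3S)-2,3-dimethyloxirane-2-carbonyl], 9-OTIPS, 6-OTBS, 12-OTBS | CC(C)(C)[Si](C)(C)O[C@H]1/C=C(\C)CC/C=C(/C)[C@@H](O[Si](C(C)C)(C(C)C)C(C)C)[C@H](OC(=O)[C@@]2(C)O[C@H]2C)[C@H]1C(=C)CO[Si](C)(C)C(C)(C)C | intermediate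
40 | 6,12-diol (6S,7S,8R,9R): 8-ester, 9-OTIPS | O[C@H]1/C=C(\C)CC/C=C(/C)[C@@H](O[Si](C(C)C)(C(C)C)C(C)C)[C@H](OC(=O)[C@@]2(C)O[C@H]2C)[C@H]1C(=C)CO | intermediate
41 | 6-hydroxy-12-al (hydroxy enal) | O[C@H]1/C=C(\C)CC/C=C(/C)[C@@H](O[Si](C(C)C)(C(C)C)C(C)C)[C@H](OC(=O)[C@@]2(C)O[C@H]2C)[C@H]1C(=C)C=O | intermediate (not isolated)
42 | 12,6-lactol (C12 epimers) | C=C1C(O)O[C@H]2/C=C(\C)CC/C=C(/C)[C@@H](O[Si](C(C)C)(C(C)C)C(C)C)[C@H](OC(=O)[C@@]3(C)O[C@H]3C)[C@@H]12 | intermediate (not isolated)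
43 | 9-O-TIPS lactone (6S,7S,8R,9R) | C=C1C(=O)O[C@H]2/C=C(\C)CC/C=C(/C)[C@@H](O[Si](C(C)C)(C(C)C)C(C)C)[C@H](OC(=O)[C@@]3(C)O[C@H]3C)[C@@H]12 | intermediate
44 | CNP0318223.3, (1(10)Z,4E,6S,7S,8R,9R)-9-hydroxy-8-[(2S,3S)-2,3-dimethyloxirane-2-carbonyloxy]germacra-1(10),4,11(13)-trien-12,6-olide | C=C1C(=O)O[C@H]2/C=C(\C)CC/C=C(/C)[C@@H](O)[C@H](OC(=O)[C@@]3(C)O[C@H]3C)[C@@H]12 | target

**Step count**

Total: 29 steps. Longest linear sequence: 21 steps (1 or 5 to 44, through steps 1–3 or 4–6, then 7–13, 16–22 and 26–29).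

**Steps most likely to fail**

Step 20. Ring closure may lose to oligomerisation, to vinylogous elimination of the C6 silanolate from the sulfonyl anion, or to γ/SN2′ alkylation in the strained ten-membered transition state. The fallback forms C2–C3 between two molecules and closes the ring at C9–C10 instead; it sets out from 21 and 17 and returns at 30. Iodo alcohol 21 is brominated (CBr4, PPh3) to (2Z)-1-bromo-3-iodobut-2-ene F3. The dianion of alcohol 17 (LiN(SiMe3)2, 2.2 equiv, THF, −78 °C) is alkylated at C3 by F3 to give the C3-alkylated iodo alcohol F4. Dess–Martin oxidation gives the iodo aldehyde F5. An intramolecular Nozaki–Hiyama–Kishi reaction (CrCl2, NiCl2 cat., DMSO/THF, high dilution) closes the ring to the macrocyclic C9 alcohol F6, and TIPSOTf/2,6-lutidine then gives 30. In this variant C9 would be set under conformational rather than chelate control, so its configuration would have to be checked at the stage of F6.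

Step 7. The enal may show poor facial selectivity toward the allylzinc (C7 and C6 relative to C8), or the syn preference of the chair may be eroded. The fallback replaces the substrate-controlled zinc reagent by a catalyst-controlled allylboration; it sets out from 8 and 4 and returns at 12. Adduct 8 is acetylated (Ac2O, DMAP) to the acetate F1. Palladium-catalysed borylation (Pd2(dba)3, B2pin2) gives the allylboronate F2, with the dioxolane cis to CH2B. Allylboration of 4 in a closed chair transition state, catalysed by the chiral phosphoric acid (R)-TRIP (expected by analogy with simple allylboronates to attack the aldehyde face that gives 6S), then acid lactonisation of hydroxy ester 11, gives 12.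

Step 21. Hydride may be delivered to C5 instead of C3 (alkene transposition), or the π-allyl complex may equilibrate and erode the E geometry of C4=C5 in the medium ring. The fallback changes from the π-allylpalladium hydride path to single-electron reduction: sodium amalgam with Na2HPO4 in MeOH/THF at −20 °C cleaves the C–S bond of 30 through its radical anion, and the allyl anion is protonated in the buffered medium to give 31 directly. No new compound arises (F0).

**Further compounds**

F1 | step 7 | methyl 2-{(acetyloxy)[(4S)-2,2-dimethyl-1,3-dioxolan-4-yl]methyl}prop-2-enoate (epimers) | COC(=O)C(=C)C(OC(C)=O)[C@@H]1COC(C)(C)O1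
F2 | step 7 | methyl (2E)-3-[(4R)-2,2-dimethyl-1,3-dioxolan-4-yl]-2-[(4,4,5,5-tetramethyl-1,3,2-dioxaborolan-2-yl)methyl]prop-2-enoate | COC(=O)/C(CB1OC(C)(C)C(C)(C)O1)=C/[C@@H]1COC(C)(C)O1
F3 | step 20 | (2Z)-1-bromo-3-iodobut-2-ene | C/C(I)=C/CBr
F4 | step 20 | C3-alkylated iodo alcohol (6S,7R,8R; C3 epimers): 10-iodo, 9-OH, 8-OPMB, 6-OTBS, 12-OTBS, 3-SO2Ph, 9,10-seco | OC[C@H](OCc1ccc(OC)cc1)[C@@H](C(=C)CO[Si](C)(C)C(C)(C)C)[C@@H](O[Si](C)(C)C(C)(C)C)/C=C(\C)C(C/C=C(/C)I)S(=O)(=O)c1ccccc1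
F5 | step 20 | iodo aldehyde (C9 aldehyde of F4) | O=C[C@H](OCc1ccc(OC)cc1)[C@@H](C(=C)CO[Si](C)(C)C(C)(C)C)[C@@H](O[Si](C)(C)C(C)(C)C)/C=C(\C)C(C/C=C(/C)I)S(=O)(=O)c1ccccc1
F6 | step 20 | macrocyclic C9 alcohol (9R; C3 epimers): 9-OH, 8-OPMB, 6-OTBS, 12-OTBS, 3-SO2Ph | CC(C)(C)[Si](C)(C)O[C@H]1/C=C(\C)C(S(=O)(=O)c2ccccc2)C/C=C(/C)[C@@H](O)[C@H](OCc2ccc(OC)cc2)[C@H]1C(=C)CO[Si](C)(C)C(C)(C)C
F0 | step 21 | none | none
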